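The seven-membered ring is cut twice: at the C7=C8 olefin and at the C3a–C4 bond (azulene numbering; C3 = isopropyl carbinol, C8a = angular methyl). This exposes a cyclopentanone enolate at C3a carrying an alkenyl group on quaternary C8a, and a four-carbon aldehyde C4–C7 that already holds the C6 tertiary carbinol. The key step exploits the latent aldol unit C3(=O)–C3a–C4(OH) and the cis olefin wedged between the fully substituted carbons C8a and C6: in one flask an equilibrating zinc aldol joins C3a to C4, then ring-closing metathesis welds C7 to C8, giving the trans-fused hydroazulenone. Isopropyl addition and acylation finish.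

Key step: step 6

Remark: ring positions follow the azulene numbering of the target (C3 isopropyl carbinol, C3a ring-fusion CH, C4 ester carbon, C6 methyl carbinol, C7=C8 olefin, C8a angular methyl); compounds 2, 6 and 17 are taken as purchasable.

Step 1
Reactants: 1 3-methylcyclopent-2-en-1-one; 2 (2-methylprop-1-en-1-yl)magnesium bromide
Product: 5 (R)-trimethyl{[3-methyl-3-(2-methylprop-1-en-1-yl)cyclopent-1-en-1-yl]oxy}silane, via alkenylalane 3 (not isolated), via aluminium enolate 4 (not isolated)
Conditions: 2, Me2AlCl, Et2O, −78 °C to rt; then 1, Cu(O2CC4H3S) (CuTC, 5 mol %), chiral phosphinamine ligand of the SimplePhos class (6 mol %), Et2O, −30 °C; then Me3SiOTf, −30 to 0 °C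
Reagents that add atoms: trimethylsilyl trifluoromethanesulfonate, C[Si](C)(C)OS(=O)(=O)C(F)(F)F
Why: Copper-catalysed asymmetric conjugate addition of an alkenylalane to a β-substituted cyclic enone creates the quaternary carbon C8a under ligand control (the ligand enantiomer that leads to the R enol ether is used), and O-silylation of the aluminium enolate by the silyl triflate stores the enolate regiospecifically on the C3a side.

Step 2
Reactants: 6 (E)-3-methylpent-2-en-4-yn-1-ol
Product: 7 [(2S,3S)-3-ethynyl-3-methyloxiran-2-yl]methanol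
Conditions: Ti(OiPr)4 (10 mol %), L-(+)-diethyl tartrate (12 mol %), t-BuOOH, 4 Å MS, CH2Cl2, −20 °C
Reagents that add atoms: tert-butyl hydroperoxide, CC(C)(C)OO
Why: Sharpless asymmetric epoxidation of an E-trisubstituted allylic alcohol, in which the titanium complex of L-(+)-tartrate delivers oxygen to the face that gives the 2S,3S epoxide (the sense known for E-3-methylalk-2-en-1-ols) and so fixes the future C6 stereocentre.

Step 3
Reactants: 7 [(2S,3S)-3-ethynyl-3-methyloxiran-2-yl]methanol
Product: 9 (R)-3-methylpent-4-ene-1,3-diol, via ynediol 8 (not isolated)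
Conditions: NaAlH2(OCH2CH2OMe)2 (Red-Al, 4 equiv), THF, 0 °C to 45 °C; Rochelle salt work-up
Reagents that add atoms: none
Why: Hydroxyl-directed hydride opening of the 2,3-epoxy alcohol at C2 (the known Red-Al route to 1,3-diols) leaves the tertiary C–O stereocentre untouched, and the tertiary propargylic aluminate then undergoes the known trans-hydroalumination of propargylic alcohols, so that protonolysis should leave the vinyl group.

Step 4
Reactants: 9 (R)-3-methylpent-4-ene-1,3-diol
Product: 10 (R)-3-methyl-1,3-bis[(triethylsilyl)oxy]pent-4-ene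
Conditions: Et3SiOTf (2.5 equiv), 2,6-lutidine, CH2Cl2, −78 to 0 °C
Reagents that add atoms: triethylsilyl trifluoromethanesulfonate, CC[Si](CC)(CC)OS(=O)(=O)C(F)(F)F
Why: Silylation with a silyl triflate and a hindered pyridine base covers both the primary and the hindered tertiary hydroxyl without touching the stereocentre.

Step 5
Reactants: 10 (R)-3-methyl-1,3-bis[(triethylsilyl)oxy]pent-4-ene
Product: 11 (R)-3-methyl-3-[(triethylsilyl)oxy]pent-4-enal
Conditions: (COCl)2, DMSO, CH2Cl2, −78 °C; 10, −78 to −40 °C; Et3N, −78 to 0 °C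
Reagents that add atoms: none
Why: Swern oxidation with selective in-situ cleavage of the primary triethylsilyl ether (the chlorosulfonium salt attacks only the unhindered silyl ether oxygen) should give the aldehyde directly while the tertiary silyl ether stays in place.

Step 6
Reactants: 5 (R)-trimethyl{[3-methyl-3-(2-methylprop-1-en-1-yl)cyclopent-1-en-1-yl]oxy}silane; 11 (R)-3-methyl-3-[(triethylsilyl)oxy]pent-4-enal
Product: 15 (3aS,4S,6R,8aR)-4-hydroxy-6,8a-dimethyl-6-[(triethylsilyl)oxy]-2,3a,4,5,6,8a-hexahydroazulen-3(1H)-one, via lithium enolate 12 (not isolated), via zinc enolate 13 (not isolated), via aldol adduct 14 (not isolated)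
Conditions: 5, MeLi, THF, 0 °C; ZnCl2, −78 °C; 11, −78 to 0 °C; AcOH (1 equiv); dilution with toluene (about 0.005 M), second-generation Hoveyda–Grubbs catalyst (5 mol %), 60 °C, argon sparge
Reagents that add atoms: none
Why: Methyllithium cleaves the silyl enol ether to the lithium enolate, which can only be the C3–C3a enolate, and zinc exchange gives a chelating enolate whose aldol addition to aldehyde 11 is reversible, so that the aldolates should drain into the most stable six-membered zinc chelate before acetic acid frees 14, after which the ruthenium alkylidene loads on the monosubstituted vinyl group next to C6 and closes onto the trisubstituted olefin on C8a with loss of 2-methylpropene. The closest known reaction types are the directed aldol addition of a regiospecifically generated zinc enolate under equilibrating conditions and ring-closing olefin metathesis, here run in one flask. The only ring closed is the seven-membered one, by metathesis of a 1,8-diene, and its size forces the new C7=C8 olefin to be cis. C3a (S) is set in the aldol stage because the aldehyde should add to the enolate face opposite the larger 2-methylprop-1-enyl group on C8a, that is cis to the angular methyl, which is what makes the later ring fusion trans, and C4 (S) follows from the anti relationship of the chair-like chelate, in which the cyclic enolate is necessarily E. C8a and C6 come in unchanged with 5 and 11. The step needs facial and anti selectivity in the aldol addition (secured by the size difference at C8a and by thermodynamic control), no epimerisation at C3a afterwards (secured by the neutral metathesis medium) and clean initiation (secured by the trisubstituted olefin, which cannot load the catalyst).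

Step 7
Reactants: 15 (3aS,4S,6R,8aR)-4-hydroxy-6,8a-dimethyl-6-[(triethylsilyl)oxy]-2,3a,4,5,6,8a-hexahydroazulen-3(1H)-one
Product: 16 (3R,3aS,4S,6R,8aR)-6,8a-dimethyl-3-(propan-2-yl)-6-[(triethylsilyl)oxy]-1,2,3,3a,4,5,6,8a-octahydroazulene-3,4-diol
Conditions: i-PrMgCl (4 equiv), CeCl3 (4 equiv, dried), THF, −78 to −40 °C; aq NH4Cl
Reagents that add atoms: isopropylmagnesium chloride, CC(C)[Mg]Cl
Why: CeCl3-promoted Grignard (organocerium) 1,2-addition to a hindered enolisable ketone, in which the reagent should approach the carbonyl from the face opposite the C3a–C4 bond and the angular C8a methyl, so that isopropyl ends cis to H-3a and the new hydroxyl cis to the methyl (3R).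

Step 8
Reactants: 16 (3R,3aS,4S,6R,8aR)-6,8a-dimethyl-3-(propan-2-yl)-6-[(triethylsilyl)oxy]-1,2,3,3a,4,5,6,8a-octahydroazulene-3,4-diol; 17 4-[(tert-butyldimethylsilyl)oxy]benzoic acid
Product: 19 (3R,3aS,4S,6R,8aR)-3-hydroxy-6,8a-dimethyl-3-(propan-2-yl)-6-[(triethylsilyl)oxy]-1,2,3,3a,4,5,6,8a-octahydroazulen-4-yl 4-[(tert-butyldimethylsilyl)oxy]benzoate, via mixed anhydride 18 (not isolated)
Conditions: 17, 2,4,6-Cl3C6H2COCl, Et3N, THF, rt; then 16, DMAP, toluene, rt to 40 °C
Reagents that add atoms: none
Why: Yamaguchi esterification should acylate only the secondary C4 hydroxyl, with retention, since the free tertiary C3 hydroxyl and the silylated tertiary C6 oxygen are too hindered for the acylpyridinium.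

Step 9
Reactants: 19 (3R,3aS,4S,6R,8aR)-3-hydroxy-6,8a-dimethyl-3-(propan-2-yl)-6-[(triethylsilyl)oxy]-1,2,3,3a,4,5,6,8a-octahydroazulen-4-yl 4-[(tert-butyldimethylsilyl)oxy]benzoate
Product: 20 (3R,3aS,4S,6R,8aR)-3,6-dihydroxy-6,8a-dimethyl-3-(propan-2-yl)-1,2,3,3a,4,5,6,8a-octahydroazulen-4-yl 4-hydroxybenzoate
Conditions: Bu4NF, AcOH (1:1), THF, 0 °C to rt
Reagents that add atoms: none
Why: Fluoride-induced desilylation buffered by acetic acid should remove the aryl tert-butyldimethylsilyl ether and the tertiary triethylsilyl ether together, the near-neutral medium sparing the benzoate ester (no acyl migration) and the acid-labile tertiary allylic alcohol.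

Compound list
1 | 3-methylcyclopent-2-en-1-one | CC1=CC(=O)CC1 | starting material
2 | (2-methylprop-1-en-1-yl)magnesium bromide | CC(C)=C[Mg]Br | starting material
3 | dimethyl(2-methylprop-1-en-1-yl)alane | CC(C)=C[Al](C)C | intermediate (not isolated)
4 | dimethylaluminium (R)-3-methyl-3-(2-methylprop-1-en-1-yl)cyclopent-1-en-1-olate | C[Al](C)OC1=C[C@@](C)(C=C(C)C)CC1 | intermediate (not isolated)
5 | (R)-trimethyl{[3-methyl-3-(2-methylprop-1-en-1-yl)cyclopent-1-en-1-yl]oxy}silane | C[Si](C)(C)OC1=C[C@@](C)(C=C(C)C)CC1 | intermediate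
6 | (E)-3-methylpent-2-en-4-yn-1-ol | OC/C=C(\C)C#C | starting material
7 | [(2S,3S)-3-ethynyl-3-methyloxiran-2-yl]methanol | OC[C@@H]1O[C@@]1(C)C#C | intermediate
8 | (R)-3-methylpent-4-yne-1,3-diol | OCC[C@@](C)(O)C#C | intermediate (not isolated)
9 | (R)-3-methylpent-4-ene-1,3-diol | OCC[C@@](C)(O)C=C | intermediate
10 | (R)-3-methyl-1,3-bis[(triethylsilyl)oxy]pent-4-ene | CC[Si](CC)(CC)OCC[C@@](C)(O[Si](CC)(CC)CC)C=C | intermediate
11 | (R)-3-methyl-3-[(triethylsilyl)oxy]pent-4-enal | O=CC[C@@](C)(O[Si](CC)(CC)CC)C=C | intermediate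
12 | lithium (R)-3-methyl-3-(2-methylprop-1-en-1-yl)cyclopent-1-en-1-olate | [Li]OC1=C[C@@](C)(C=C(C)C)CC1 | intermediate (not isolated)
13 | chlorozinc (R)-3-methyl-3-(2-methylprop-1-en-1-yl)cyclopent-1-en-1-olate | Cl[Zn]OC1=C[C@@](C)(C=C(C)C)CC1 | intermediate (not isolated)
14 | (2S,3R)-2-[(1S,3R)-1-hydroxy-3-methyl-3-[(triethylsilyl)oxy]pent-4-en-1-yl]-3-methyl-3-(2-methylprop-1-en-1-yl)cyclopentan-1-one | O=C1CC[C@](C)(C=C(C)C)[C@H]1[C@@H](O)C[C@@](C)(O[Si](CC)(CC)CC)C=C | intermediate (not isolated)
15 | (3aS,4S,6R,8aR)-4-hydroxy-6,8a-dimethyl-6-[(triethylsilyl)oxy]-2,3a,4,5,6,8a-hexahydroazulen-3(1H)-one | O=C1CC[C@]2(C)C=C[C@](C)(O[Si](CC)(CC)CC)C[C@H](O)[C@H]21 | intermediate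
16 | (3R,3aS,4S,6R,8aR)-6,8a-dimethyl-3-(propan-2-yl)-6-[(triethylsilyl)oxy]-1,2,3,3a,4,5,6,8a-octahydroazulene-3,4-diol | CC(C)[C@]1(O)CC[C@]2(C)C=C[C@](C)(O[Si](CC)(CC)CC)C[C@H](O)[C@H]21 | intermediate
17 | 4-[(tert-butyldimethylsilyl)oxy]benzoic acid | CC(C)(C)[Si](C)(C)Oc1ccc(cc1)C(O)=O | starting material
18 | 4-[(tert-butyldimethylsilyl)oxy]benzoic 2,4,6-trichlorobenzoic anhydride | CC(C)(C)[Si](C)(C)Oc1ccc(cc1)C(=O)OC(=O)c1c(Cl)cc(Cl)cc1Cl | intermediate (not isolated)
19 | (3R,3aS,4S,6R,8aR)-3-hydroxy-6,8a-dimethyl-3-(propan-2-yl)-6-[(triethylsilyl)oxy]-1,2,3,3a,4,5,6,8a-octahydroazulen-4-yl 4-[(tert-butyldimethylsilyl)oxy]benzoate | CC(C)[C@]1(O)CC[C@]2(C)C=C[C@](C)(O[Si](CC)(CC)CC)C[C@H](OC(=O)c3ccc(O[Si](C)(C)C(C)(C)C)cc3)[C@H]21 | intermediate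
20 | (3R,3aS,4S,6R,8aR)-3,6-dihydroxy-6,8a-dimethyl-3-(propan-2-yl)-1,2,3,3a,4,5,6,8a-octahydroazulen-4-yl 4-hydroxybenzoate | CC(C)[C@]1(O)CC[C@]2(C)C=C[C@](C)(O)C[C@H](OC(=O)c3ccc(O)cc3)[C@H]21 | target

Total step count: 9 steps. Longest linear sequence: 8 steps (steps 2 to 9, from 6 to 20).

Steps most likely to fail

Step 6. The aldol stage may discriminate the two faces of the C3a enolate poorly, because methyl and 2-methylprop-1-enyl on C8a differ only moderately in size. The ring closure may also stall, since both olefins sit on fully substituted carbons. Prolonged heating could then cause retro-aldol cleavage or epimerisation at C3a. Fallback, from 14 back to the route at 16: the aldol adduct 14 is isolated after the zinc aldol stage, which also allows the minor C3a epimer to be removed. Its ketone is first converted with i-PrMgCl/CeCl3 into the monocyclic isopropyl carbinol F1. One equivalent of ozone (pyridine, CH2Cl2, −78 °C; Me2S) should cleave only the electron-rich trisubstituted olefin to the neopentyl aldehyde F2. Ph3P=CH2 turns this into the divinyl compound F3. Ring-closing metathesis of this less hindered 1,8-diene (second-generation Grubbs catalyst, CH2Cl2, 40 °C), now free of an epimerisable ketone, returns to 16.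

Step 1. The conjugate addition may lose enantioselectivity on the five-membered enone or be diverted into 1,2-addition, and O-silylation of the aluminium enolate may be incomplete. Fallback, from 2 back to the route at 5: the roles of the two carbon groups on C8a are exchanged. Grignard reagent 2 adds 1,2 to commercial 3-ethoxycyclopent-2-en-1-one to give, as its magnesium alkoxide, 3-ethoxy-1-(2-methylprop-1-en-1-yl)cyclopent-2-en-1-ol F4. Dilute acid work-up (Stork–Danheiser transposition) gives the extended dienone 3-(2-methylprop-1-en-1-yl)cyclopent-2-en-1-one F5. A 1,4-selective addition of MeMgBr, catalysed by Cu(OTf)2 and a chiral imidazolinium carbene precursor, then creates the same quaternary carbon as the bromomagnesium enolate F6. Me3SiCl/Et3N converts F6 into 5.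

Step 7. The hindered ketone may enolise or undergo retro-aldol cleavage as its β-alkoxide instead of adding the reagent, and the secondary organometallic may reduce it by β-hydride transfer. Fallback, from 15 back to the route at 16: the less basic sp2 reagent isopropenylmagnesium bromide with CeCl3 is added instead and should give the isopropenyl carbinol F7. Its 1,1-disubstituted olefin is then hydrogenated selectively (H2, RhCl(PPh3)3, benzene, rt), the ring olefin between two quaternary carbons being left untouched, which returns to 16.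

Further compounds
F1 | step 6 | (1R,2S,3R)-2-[(1S,3R)-1-hydroxy-3-methyl-3-[(triethylsilyl)oxy]pent-4-en-1-yl]-3-methyl-3-(2-methylprop-1-en-1-yl)-1-(propan-2-yl)cyclopentan-1-ol | CC(C)[C@]1(O)CC[C@](C)(C=C(C)C)[C@H]1[C@@H](O)C[C@@](C)(O[Si](CC)(CC)CC)C=C
F2 | step 6 | (1S,2S,3R)-3-hydroxy-2-[(1S,3R)-1-hydroxy-3-methyl-3-[(triethylsilyl)oxy]pent-4-en-1-yl]-1-methyl-3-(propan-2-yl)cyclopentane-1-carbaldehyde | CC(C)[C@]1(O)CC[C@](C)(C=O)[C@H]1[C@@H](O)C[C@@](C)(O[Si](CC)(CC)CC)C=C
F3 | step 6 | (1R,2S,3R)-3-ethenyl-2-[(1S,3R)-1-hydroxy-3-methyl-3-[(triethylsilyl)oxy]pent-4-en-1-yl]-3-methyl-1-(propan-2-yl)cyclopentan-1-ol | CC(C)[C@]1(O)CC[C@](C)(C=C)[C@H]1[C@@H](O)C[C@@](C)(O[Si](CC)(CC)CC)C=C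
F4 | step 1 | 3-ethoxy-1-(2-methylprop-1-en-1-yl)cyclopent-2-en-1-ol (racemic) | CCOC1=CC(O)(C=C(C)C)CC1
F5 | step 1 | 3-(2-methylprop-1-en-1-yl)cyclopent-2-en-1-one | CC(C)=CC1=CC(=O)CC1
F6 | step 1 | bromomagnesium (R)-3-methyl-3-(2-methylprop-1-en-1-yl)cyclopent-1-en-1-olate | Br[Mg]OC1=C[C@@](C)(C=C(C)C)CC1
F7 | step 7 | (3S,3aS,4S,6R,8aR)-6,8a-dimethyl-3-(prop-1-en-2-yl)-6-[(triethylsilyl)oxy]-1,2,3,3a,4,5,6,8a-octahydroazulene-3,4-diol | C=C(C)[C@]1(O)CC[C@]2(C)C=C[C@](C)(O[Si](CC)(CC)CC)C[C@H](O)[C@H]21
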